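## Structural features

Numbering follows bicyclo[3.2.1]octane: C1 (bridgehead CH), C2 (enone C=O), C3 (C–OMe), C4 (vinyl CH), C5 (allyl-bearing bridgehead), C6 (CH–CH3), C7 (CH–aryl), C8 (bridging C=O).

Kadsurenin D is a bicyclo[3.2.1]octane neolignan: a cyclopentanone ring (C1, C7, C6, C5, C8) and a cyclohexenone ring (C1, C2, C3, C4, C5, C8) share the bridgeheads C1 and C5 and the bridging ketone C8, and C1–C7 form the seven-membered ring of the bicycle. The three-carbon bridge is a 2-alkoxy enone (C2=O, C3–OMe, C3=C4). The two-carbon bridge carries the 3,4-dimethoxyphenyl group on C7 and a methyl group on C6, and C5 is quaternary and carries the allyl group. Four stereocentres are contiguous, C1 (S), C7 (R), C6 (R) and C5 (S); the aryl group is exo (on the side of C8) and the methyl group endo, so they are trans. Fragile points: C1 lies between C2=O and C8=O and cannot enolise, so this 1,3-dione is open to retro-Claisen cleavage by nucleophilic base; the enol ether is acid-sensitive; the terminal allyl double bond excludes hydrogenation and hydroboration and can move into conjugation under strong base or metal hydrides. The real difficulty is the quaternary bridgehead C5 flanked by C4, C6 and C8 in a single enantiomer, together with the trans arrangement at C6/C7. The key step exploits two facts: C2–C3–C4 bears oxygen on C2 and C3 in the pattern of a 1-alkoxy-2-oxyallyl cation, and C1, C7, C6, C5 with C8 are the ring carbons of a cyclopentadienone, used as its dimethyl ketal, whose diene termini are C1 and C5.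

## Logic of the disconnections

17 ⇒ 16. The O–CH3 bond on C3 is cut. Because C1 is a bridgehead, 16 is the only enol the 2,3-dione can form, so the position of the methoxy group is fixed by structure. The forward step must alkylate on oxygen under conditions that are neither basic nor nucleophilic.

16 ⇒ 14 (through 15). C2 is taken back from ketone to secondary alcohol. The gain is that 14 is the directly unmasked form of a cycloadduct that carries oxygen on C2 and C3. The forward oxidation must leave the allyl group and the electron-rich arene alone and must not cleave the C2–C3 bond.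

14 ⇒ 13. The benzylic O–C bond of the ether on C2 and the two C8–OCH3 bonds are restored. Keeping the acyloin and the bridging ketone masked removes every enolisable or electrophilic carbonyl except C3 during C–C bond formation at C7. The forward step is one acid treatment that must spare the allyl group and must not let the benzylic cation alkylate the arene.

13 ⇒ 11 + 12. The C7–aryl bond and the C6–H bond are cut, which returns the C6=C7 double bond. The arene becomes a simple boronic acid, and C6 and C7 are set together by one syn addition. The forward step must choose the strained ring alkene over the allyl group, put the aryl group on C7, and add on the exo face.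

11 ⇒ 5 + 9 (through 10). This is the key disconnection: C1–C2 and C4–C5 are cut. The bicycle falls into a flat, achiral diene and an acyclic three-carbon unit; two rings, three stereocentres and both bridge oxygens are accounted for. The forward step must pair the alkoxy-bearing carbon with C1 and the methylene carbon with C5, close to the seven-membered ring rather than a five-membered one, and use one face of the cation.

5 ⇒ 4 ⇒ 3 ⇒ 1 (through 2). The second ring double bond of 5 is traced to H and Br on adjacent carbons, the two ketal C–O bonds to a ketone, and the C–Br bond to the α′-position of 1. 1 is commercial and already holds allyl and methyl on a tetrasubstituted double bond. The forward steps need kinetic α′-enolisation, ketalisation without double-bond shift, and elimination without allyl migration; 5 must be used promptly.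

9 ⇒ 8 ⇒ 6 + 7. The O–Si bond and then the two acetal C–O bonds are cut. With two identical chiral alkoxy groups there is no stereocentre at the acetal carbon, and whichever group leaves, the cation carries the auxiliary. The forward steps need a double acetal exchange without racemisation of 7 and kinetic enolisation at the methyl group.

## Other disconnections considered

Alternative 1: The cut goes through C6–C7 and the C5–allyl bond; C2 and C4 remain as exocyclic one-carbon stubs and C3 is still missing. In the forward step the cross-conjugated dienone methyl 3-(3,4-dimethoxyphenyl)-2-{2-[(4-methoxybenzyloxy)methyl]but-2-enoyl}acrylate A1 would undergo 4π conrotatory closure under Cu(OTf)2 and a chiral bis(oxazoline), and the oxyallyl cation (C5–C8–C1) would be captured at C5 by allyltrimethylsilane to give the cyclopentanone A2.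
- In favour: aryl and methyl are present from the start and their trans relationship follows from conrotation of an (E,E)-dienone. On this point the alternative is better than the chosen plan, which adds the aryl group late by a step without direct precedent. Absolute control is catalytic rather than through a stoichiometric auxiliary (better), and no acid-sensitive diene is handled (better). Capture anti to the C6 methyl would give the needed configuration at C5.
- Against: enantioselective copper-catalysed Nazarov closure combined with intermolecular allylsilane capture at a fully substituted carbon is not an established package. Capture must compete with proton loss and must choose C5 over C1. The six-membered ring is not formed: C3 must still be inserted between the ester carbon and the hydroxymethyl carbon (ester to ketone in the presence of the ring ketone, intramolecular aldol condensation, adjustment of C3).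
- Comparison: structurally the chosen cycloaddition makes two rings and delivers both bridge oxygens, whereas A2 is still monocyclic. Mechanistically both key steps are cationic and each rests on one unproven selectivity (pairing of termini versus site of capture), so they are about equal in risk. In step count the chosen plan is clearly shorter (ten steps against an estimated fifteen or more).

Alternative 2: The cut is C1–C2. The achiral precursor 3-(1-allyl-2,5-dioxocyclopentyl)-2-methoxyacrylaldehyde A3 has two enantiotopic ring ketones; a chiral phosphoric acid would promote enolisation of one of them through C1 and aldol addition to the aldehyde C2 to give the bicyclic ketol A4.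
- In favour: the quaternary carbon C5 is made in an achiral compound and becomes stereogenic only in the catalytic desymmetrisation (better than an auxiliary). The methoxy enone is complete apart from the oxidation level of C2, so the three-carbon bridge would need one oxidation instead of the three closing steps of the chosen plan (better). No regiochemical question arises in the ring-forming step (better).
- Against: A4 is a strained β-hydroxy ketone that can revert by retro-aldol cleavage, so position of equilibrium and enantiomeric purity are uncertain. The two-carbon bridge arrives as C6=O/C7H2 and must become C6–CH3/C7–aryl trans. That requires differentiation of C6=O from C8=O, and the obvious sequence through a C6=C7 alkene ends at the same hydroarylation problem as the chosen plan, only later and on a more functionalised substrate.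
- Comparison: structurally A4 has the right bridge oxygens but the wrong two-carbon bridge, while the chosen adduct has the full carbon skeleton and a double bond where the aryl group must go. Mechanistically a reversible aldol stands against an irreversible cycloaddition. Step count is estimated at fourteen or more against ten.

Alternative 3: The cuts are C1–C8 and C5–C8, the one-carbon bridge. Nitromethane and DBU would add to C1 of trans-3-allyl-5-(3,4-dimethoxyphenyl)-4-methylcyclohepta-2,6-dien-1-one A5, and the nitronate would close across the ring onto C5 to give the nitro ketone A6; a Nef reaction would later give C8=O.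
- In favour: transannular double conjugate addition to a cross-conjugated cycloheptadienone is a robust and simple reaction type. Aryl and methyl are in place before the bicycle closes (better than the chosen plan). No Lewis acid or labile ketal is involved (better).
- Against: the absolute configuration must already be present in A5, a trisubstituted seven-membered dienone whose enantioselective synthesis is a multi-step problem in itself. The first addition at C1 is expected anti to the neighbouring aryl group, which would place the bridge opposite to aryl and lead to the endo-aryl series unless the additions equilibrate. The second addition must form the quaternary centre at a β,β-disubstituted carbon. The bridge then carries only the C3 ketone, and oxygen must be introduced at C2 rather than C4 with only a modest steric difference to tell the two methylene groups apart; the chosen plan delivers that oxygen at C2 with the three-carbon partner.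
- Comparison: structurally both plans reach the bicycle in one step, but A6 lacks the C2 oxygen and the chosen adduct lacks the aryl group. Mechanistically the anionic sequence is milder, but its facial course is set by the substrate in the wrong sense, whereas the chosen plan relies on an auxiliary. Step count is estimated at thirteen or more plus the synthesis of A5, against ten.

Key step: step 6

Assumption: the (S)-1-phenylethoxy group is taken to direct the diene to the face of the cation that gives the (1R,5R) skeleton of 11; should the sense be opposite, (R)-1-phenylethanol replaces 7 in step 4 with no other change.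

## Route

Step 1
Reactants: 1 2-allyl-3-methylcyclopent-2-en-1-one
Product: 3 2-allyl-5-bromo-3-methylcyclopent-2-en-1-one (racemic), via silyl dienol ether 2 (not isolated)
Conditions: LiN(iPr)2, TMSCl (in situ quench), THF, −78 °C; then NBS, −78 → 0 °C
Reagents that add atoms: N-bromosuccinimide, O=C1CCC(=O)N1Br
Why: Kinetic deprotonation of a 2,3-disubstituted cyclopentenone by a lithium amide takes place at the α′-methylene, and the cross-conjugated silyl dienol ether 2 is brominated at that carbon much faster than either C=C bond reacts (halogenation of a silyl enol ether); the new stereocentre is racemic and is destroyed in step 3.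

Step 2
Reactants: 3 2-allyl-5-bromo-3-methylcyclopent-2-en-1-one
Product: 4 1-allyl-4-bromo-5,5-dimethoxy-2-methylcyclopent-1-ene (racemic)
Conditions: HC(OMe)3, MeOH, TsOH·H2O (5 mol %), 0 °C → rt; then Et3N
Reagents that add atoms: trimethyl orthoformate, COC(OC)OC
Why: Acid-catalysed ketalisation with the orthoformate as water scavenger; the β-carbon of the enone is fully substituted, so conjugate addition of methanol is not expected, and the α-bromine disfavours loss of methanol from the ketal to an enol ether.

Step 3
Reactants: 4 1-allyl-4-bromo-5,5-dimethoxy-2-methylcyclopent-1-ene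
Product: 5 1-allyl-5,5-dimethoxy-2-methylcyclopenta-1,3-diene
Conditions: KOtBu (1.2 equiv), THF, 0 °C, 30 min; cold pentane/aq NaHCO3 work-up; solution used at once
Reagents that add atoms: none
Why: E2 dehydrobromination in which the only β-hydrogens are the allylic ones of the ring methylene, so only the conjugated diene can form; the dimethyl ketal is kept because acyclic ketals of cyclopentadienone dimerise far more slowly than cyclic ones, and short contact with the base at 0 °C should limit migration of the allyl double bond.

Step 4
Reactants: 6 pyruvaldehyde dimethyl acetal (1,1-dimethoxypropan-2-one); 7 (S)-1-phenylethanol (2.5 equiv)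
Product: 8 1,1-bis[(S)-1-phenylethoxy]propan-2-one
Conditions: PPTS (5 mol %), cyclohexane, 70 °C, condensate returned through 5 Å molecular sieves
Reagents that add atoms: none
Why: Acid-catalysed transacetalisation driven by removal of methanol; the alcohol reacts through oxygen, so its stereocentre is untouched, and the mild pyridinium acid is chosen to avoid ionisation of the benzylic alcohol.

Step 5
Reactants: 8 1,1-bis[(S)-1-phenylethoxy]propan-2-one
Product: 9 2-(triethylsilyloxy)acrolein bis[(S)-1-phenylethyl] acetal
Conditions: LiN(iPr)2, Et3SiCl (in situ quench), THF, −78 → 0 °C; Et3N; filtration through basic alumina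
Reagents that add atoms: chlorotriethylsilane, CC[Si](Cl)(CC)CC
Why: Kinetic enolisation occurs at the methyl group and not at the acetal C–H, which is shielded by two secondary alkoxy groups; O-silylation then gives the enol silane.

Step 6
Reactants: 5 1-allyl-5,5-dimethoxy-2-methylcyclopenta-1,3-diene (1.5 equiv); 9 2-(triethylsilyloxy)acrolein bis[(S)-1-phenylethyl] acetal
Product: 11 (1R,2S,5R)-5-allyl-8,8-dimethoxy-6-methyl-2-[(S)-1-phenylethoxy]bicyclo[3.2.1]oct-6-en-3-one, via alkoxysilyloxyallyl cation triflate 10 (not isolated)
Conditions: TMSOTf (0.2 equiv), CH2Cl2, −95 → −78 °C; Et3N quench at −78 °C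
Reagents that add atoms: none
Why: TMSOTf removes one 1-phenylethoxy group from 9 to give the oxocarbenium ion 10, a 1-alkoxy-2-silyloxyallyl cation, which adds across the termini of the s-cis-locked diene 5; loss of the triethylsilyl group from the resulting silyloxocarbenium ion gives the C3 ketone and a silyl triflate that carries the chain, so the acid is catalytic. The closest known reaction type is the Lewis-acid-induced (4+3) cycloaddition of 2-silyloxyacrolein acetals with furans and cyclopentadienes, including 1-phenylethyl acetals for absolute control. The first bond (C1–C2) is intermolecular; the second (C4–C5) closes the seven-membered ring by a 7-endo-trig attack of the enol silane carbon on the ring allyl cation and, counted through C8, the six-membered ring by a 6-exo-trig attack (enol double bond inside the ring in both), which in the concerted limit is a suprafacial compact (4+3) transition state. C1 and C5 are formed cis because both bonds are made on one face of the planar diene, and their absolute sense is decided by the (S)-1-phenylethoxy group on the cation, since the two faces of 5 are equivalent. C2 is set by the Z geometry of the cation and the compact approach, which place the alkoxy group equatorial, away from the C8 methoxy group that lies over the three-carbon bridge; this centre is removed in step 9. The step needs the right pairing of termini, closure at C5 rather than C7, and one face of the cation: the pairing is the sterically matched one (bulky alkoxy-bearing carbon at the CH terminus, methylene carbon at the fully substituted terminus), the ring allyl cation carries most of its charge on the tertiary carbon C5, and the facial choice rests on the auxiliary. The ketal of 5 resists ionisation because that would give a cyclopentadienyl cation, and the two identical alkoxy groups of 9 ensure that only the auxiliary-bearing cation can form.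

Step 7
Reactants: 11 (1R,2S,5R)-5-allyl-8,8-dimethoxy-6-methyl-2-[(S)-1-phenylethoxy]bicyclo[3.2.1]oct-6-en-3-one; 12 3,4-dimethoxyphenylboronic acid (3 equiv)
Product: 13 (1R,2S,5R,6R,7R)-5-allyl-7-(3,4-dimethoxyphenyl)-8,8-dimethoxy-6-methyl-2-[(S)-1-phenylethoxy]bicyclo[3.2.1]octan-3-one
Conditions: [Rh(OH)(cod)]2 (5 mol %), 1,4-dioxane/H2O 10:1, 80 °C
Reagents that add atoms: none
Why: Proposed new method: transmetalation of 12 gives an aryl complex of monovalent rhodium, which inserts the strained C6=C7 bond syn on the exo face (the endo face is covered by the C2–C3–C4 bridge) with the aryl group going to the less substituted C7; the C6–Rh bond is then protonated by water with retention, directly or after a 1,4-shift of rhodium to the ortho position of the new aryl ring, so that aryl on C7 and hydrogen on C6 are both exo and aryl and methyl are trans. The closest known reaction type is the rhodium-catalysed hydroarylation of disubstituted norbornene-type alkenes with arylboronic acids, which unstrained monosubstituted alkenes such as the allyl group do not undergo.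

Step 8
Reactants: 13 (1R,2S,5R,6R,7R)-5-allyl-7-(3,4-dimethoxyphenyl)-8,8-dimethoxy-6-methyl-2-[(S)-1-phenylethoxy]bicyclo[3.2.1]octan-3-one
Product: 14 (1R,2S,5R,6R,7R)-5-allyl-7-(3,4-dimethoxyphenyl)-2-hydroxy-6-methylbicyclo[3.2.1]octane-3,8-dione (C2 epimer or ketol tautomer immaterial)
Conditions: CF3CO2H/H2O 9:1, 1,3,5-trimethoxybenzene (5 equiv), 0 °C → rt
Reagents that add atoms: water, O
Why: SN1 cleavage of the secondary benzylic ether and hydrolysis of the bridging ketal in one acid treatment; trimethoxybenzene traps the 1-phenylethyl cation so that it does not alkylate the dimethoxyphenyl ring, and the C2–O bond is not broken.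

Step 9
Reactants: 14 (1R,2S,5R,6R,7R)-5-allyl-7-(3,4-dimethoxyphenyl)-2-hydroxy-6-methylbicyclo[3.2.1]octane-3,8-dione
Product: 16 (1S,5S,6R,7R)-5-allyl-7-(3,4-dimethoxyphenyl)-3-hydroxy-6-methylbicyclo[3.2.1]oct-3-ene-2,8-dione, via 2,3,8-trione 15 (not isolated)
Conditions: Dess–Martin periodinane (1.2 equiv), CH2Cl2, 0 °C → rt
Reagents that add atoms: none
Why: Periodinane oxidation of the α-hydroxy ketone to the 1,2-dione under non-basic conditions; 15 enolises at once to 16 because C4 carries the only enolisable hydrogens next to the dione (C1 is a bridgehead).

Step 10
Reactants: 16 (1S,5S,6R,7R)-5-allyl-7-(3,4-dimethoxyphenyl)-3-hydroxy-6-methylbicyclo[3.2.1]oct-3-ene-2,8-dione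
Product: 17 kadsurenin D, (1S,5S,6R,7R)-5-allyl-7-(3,4-dimethoxyphenyl)-3-methoxy-6-methylbicyclo[3.2.1]oct-3-ene-2,8-dione
Conditions: TMSCHN2 (2 M in hexanes), toluene/MeOH 4:1, 0 °C → rt
Reagents that add atoms: (trimethylsilyl)diazomethane, C[Si](C)(C)C=[N+]=[N-]
Why: The acidic enol protonates the diazoalkane and, after desilylation by methanol, the methyldiazonium ion methylates the enolate oxygen; no base or nucleophile is present that could open the non-enolisable 1,3-dione, and C1, C5, C6 and C7 are untouched.

## Compound list

1 | 2-allyl-3-methylcyclopent-2-en-1-one | C=CCC1=C(C)CCC1=O | starting material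
2 | 2-allyl-1-methyl-3-(trimethylsilyloxy)cyclopenta-1,3-diene | C=CCC1=C(C)CC=C1O[Si](C)(C)C | intermediate
3 | 2-allyl-5-bromo-3-methylcyclopent-2-en-1-one (racemic) | C=CCC1=C(C)CC(Br)C1=O | intermediate
4 | 1-allyl-4-bromo-5,5-dimethoxy-2-methylcyclopent-1-ene (racemic) | C=CCC1=C(C)CC(Br)C1(OC)OC | intermediate
5 | 1-allyl-5,5-dimethoxy-2-methylcyclopenta-1,3-diene | C=CCC1=C(C)C=CC1(OC)OC | intermediate
6 | pyruvaldehyde dimethyl acetal (1,1-dimethoxypropan-2-one) | CC(=O)C(OC)OC | starting material
7 | (S)-1-phenylethanol | C[C@H](O)c1ccccc1 | starting material
8 | 1,1-bis[(S)-1-phenylethoxy]propan-2-one | CC(=O)C(O[C@@H](C)c1ccccc1)O[C@@H](C)c1ccccc1 | intermediate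
9 | 2-(triethylsilyloxy)acrolein bis[(S)-1-phenylethyl] acetal | C=C(O[Si](CC)(CC)CC)C(O[C@@H](C)c1ccccc1)O[C@@H](C)c1ccccc1 | intermediate
10 | [(S)-1-phenylethyl][2-(triethylsilyloxy)prop-2-en-1-ylidene]oxonium triflate | C=C(O[Si](CC)(CC)CC)C=[O+][C@@H](C)c1ccccc1.[O-]S(=O)(=O)C(F)(F)F | intermediate
11 | (1R,2S,5R)-5-allyl-8,8-dimethoxy-6-methyl-2-[(S)-1-phenylethoxy]bicyclo[3.2.1]oct-6-en-3-one | C=CC[C@]12CC(=O)[C@@H](O[C@@H](C)c3ccccc3)[C@H](C1(OC)OC)C=C2C | intermediate
12 | 3,4-dimethoxyphenylboronic acid | OB(O)c1ccc(OC)c(OC)c1 | starting material
13 | (1R,2S,5R,6R,7R)-5-allyl-7-(3,4-dimethoxyphenyl)-8,8-dimethoxy-6-methyl-2-[(S)-1-phenylethoxy]bicyclo[3.2.1]octan-3-one | C=CC[C@]12CC(=O)[C@@H](O[C@@H](C)c3ccccc3)[C@H](C1(OC)OC)[C@H](c1ccc(OC)c(OC)c1)[C@H]2C | intermediate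
14 | (1R,2S,5R,6R,7R)-5-allyl-7-(3,4-dimethoxyphenyl)-2-hydroxy-6-methylbicyclo[3.2.1]octane-3,8-dione | C=CC[C@]12CC(=O)[C@@H](O)[C@H](C1=O)[C@H](c1ccc(OC)c(OC)c1)[C@H]2C | intermediate
15 | (1S,5R,6R,7R)-5-allyl-7-(3,4-dimethoxyphenyl)-6-methylbicyclo[3.2.1]octane-2,3,8-trione | C=CC[C@]12CC(=O)C(=O)[C@H](C1=O)[C@H](c1ccc(OC)c(OC)c1)[C@H]2C | intermediate
16 | (1S,5S,6R,7R)-5-allyl-7-(3,4-dimethoxyphenyl)-3-hydroxy-6-methylbicyclo[3.2.1]oct-3-ene-2,8-dione | C=CC[C@]12C=C(O)C(=O)[C@H](C1=O)[C@H](c1ccc(OC)c(OC)c1)[C@H]2C | intermediate
17 | kadsurenin D, (1S,5S,6R,7R)-5-allyl-7-(3,4-dimethoxyphenyl)-3-methoxy-6-methylbicyclo[3.2.1]oct-3-ene-2,8-dione | C=CC[C@]12C=C(OC)C(=O)[C@H](C1=O)[C@H](c1ccc(OC)c(OC)c1)[C@H]2C | target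

## Step count and least certain steps

Total: 10 steps. Longest linear sequence: 8 steps (1 → 3 → 4 → 5 → 11 → 13 → 14 → 16 → 17, steps 1, 2, 3, 6, 7, 8, 9, 10); the branch from 6 and 7 (steps 4 and 5) joins at step 6.

In step 7, the step that carries the label, the most likely failure is that the alkyl-rhodium intermediate on the tertiary carbon C6 undergoes β-hydride elimination toward the methyl group, with the rhodium hydride so formed moving the allyl double bond into conjugation. Insertion may also not occur at all, because the alkene is trisubstituted and one C8 methoxy group lies over its exo face. The fallback uses only known reaction types; it sets out from 11 and comes back at 13.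
- Allylic oxidation of the C6 methyl group (SeO2, tBuOOH, CH2Cl2) should give (1R,2S,5R)-5-allyl-6-(hydroxymethyl)-8,8-dimethoxy-2-[(S)-1-phenylethoxy]bicyclo[3.2.1]oct-6-en-3-one F1; the trisubstituted alkene reacts in preference to the monosubstituted one.
- MnO2 should give the enal (1R,2S,5R)-5-allyl-8,8-dimethoxy-3-oxo-2-[(S)-1-phenylethoxy]bicyclo[3.2.1]oct-6-ene-6-carbaldehyde F2.
- The alkene is now an acceptor, so conjugate addition of 12 of the Hayashi–Miyaura type ([Rh(OH)(cod)]2, dioxane/H2O) should deliver the aryl group to C7 from the exo face; after equilibration of the enolisable aldehyde it should give the trans aldehyde (1R,2S,5R,6R,7R)-5-allyl-7-(3,4-dimethoxyphenyl)-8,8-dimethoxy-3-oxo-2-[(S)-1-phenylethoxy]bicyclo[3.2.1]octane-6-carbaldehyde F3.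
- Condensation with TsNHNH2 should give the tosylhydrazone of that aldehyde F4, and reduction with catecholborane followed by NaOAc·3H2O (Caglioti-type reduction) should convert the formyl carbon into the methyl group of 13.

In step 6, the key step, the most likely failure is reversed pairing of the termini: if bond formation is led by the methylene carbon of 10 at the unhindered diene terminus, the alkoxy-bearing carbon ends up on C5 and the oxygen pattern of the bridge is transposed. A regioisomer formed through the same face of the cation lies on the opposite face of the diene and therefore has the mirror-image skeleton, so the fallback uses the other enantiomer of the alcohol. A wrong sense of induction alone is covered by the assumption stated before step 1. The fallback sets out from 5 and 6 and comes back at 14.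
- 6 and commercial (R)-1-phenylethanol should give 1,1-bis[(R)-1-phenylethoxy]propan-2-one F5 and its enol silane 2-(triethylsilyloxy)acrolein bis[(R)-1-phenylethyl] acetal F6 as in steps 4 and 5.
- Cycloaddition with 5 under the conditions of step 6 would then give (1S,4R,5S)-5-allyl-8,8-dimethoxy-6-methyl-4-[(R)-1-phenylethoxy]bicyclo[3.2.1]oct-6-en-3-one F7, which has the bridgehead configuration of the target.
- SmI2 in THF/MeOH at −78 °C should remove the α-alkoxy group and give (1S,5R)-5-allyl-8,8-dimethoxy-6-methylbicyclo[3.2.1]oct-6-en-3-one F8.
- Arylation as in step 7 (or by its fallback) should give (1S,5R,6R,7R)-5-allyl-7-(3,4-dimethoxyphenyl)-8,8-dimethoxy-6-methylbicyclo[3.2.1]octan-3-one F9.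
- Kinetic enolisation with KN(SiMe3)2 is expected at C2, the methylene next to the CH bridgehead, rather than at C4 next to the quaternary C5; oxidation of the enolate with 2-(phenylsulfonyl)-3-phenyloxaziridine should give (1R,2S,5R,6R,7R)-5-allyl-7-(3,4-dimethoxyphenyl)-2-hydroxy-8,8-dimethoxy-6-methylbicyclo[3.2.1]octan-3-one F10 (C2 epimer immaterial).
- Aqueous CF3CO2H should hydrolyse the ketal to 14.

In step 3 the most likely failure is base-induced migration of the allyl double bond into conjugation with the new diene, together with Diels–Alder dimerisation of 5 during isolation. The fallback replaces the base-induced elimination by a thermal syn elimination under neutral conditions; it sets out from 1 and comes back at 5.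
- The kinetic enolate of 1 (LiN(iPr)2, THF, −78 °C) is selenenylated with PhSeBr to 2-allyl-3-methyl-5-(phenylselanyl)cyclopent-2-en-1-one F11.
- Ketalisation as in step 2 should give 1-allyl-5,5-dimethoxy-2-methyl-4-(phenylselanyl)cyclopent-1-ene F12.
- Oxidation with H2O2/pyridine in CH2Cl2 at 0 °C should give the selenoxide 1-allyl-5,5-dimethoxy-2-methyl-4-(phenylseleninyl)cyclopent-1-ene F13, which is not isolated and can eliminate only toward the ring methylene to give 5.

In step 4 the most likely failure is stalling after the first exchange, because the second bulky alkoxy group enters slowly, with acid-induced ionisation of the benzylic alcohol (racemisation, ether formation) on forcing. The fallback needs only one exchange and relies on preferential departure of the smaller methoxy group in the ionisation; it sets out from 6 and 7 and comes back at 11.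
- One equivalent of 7 under the same catalysis should give 1-methoxy-1-[(S)-1-phenylethoxy]propan-2-one F14 (both epimers at the acetal carbon).
- Silylation as in step 5 should give its enol silane triethyl({3-methoxy-3-[(S)-1-phenylethoxy]prop-1-en-2-yl}oxy)silane F15.
- Under the conditions of step 6, F15 should lose the methoxy group, form the same cation 10 and give 11 with 5.

## Further compounds

F1 | step 7 | (1R,2S,5R)-5-allyl-6-(hydroxymethyl)-8,8-dimethoxy-2-[(S)-1-phenylethoxy]bicyclo[3.2.1]oct-6-en-3-one | C=CC[C@]12CC(=O)[C@@H](O[C@@H](C)c3ccccc3)[C@H](C1(OC)OC)C=C2CO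
F2 | step 7 | (1R,2S,5R)-5-allyl-8,8-dimethoxy-3-oxo-2-[(S)-1-phenylethoxy]bicyclo[3.2.1]oct-6-ene-6-carbaldehyde | C=CC[C@]12CC(=O)[C@@H](O[C@@H](C)c3ccccc3)[C@H](C1(OC)OC)C=C2C=O
F3 | step 7 | (1R,2S,5R,6R,7R)-5-allyl-7-(3,4-dimethoxyphenyl)-8,8-dimethoxy-3-oxo-2-[(S)-1-phenylethoxy]bicyclo[3.2.1]octane-6-carbaldehyde | C=CC[C@]12CC(=O)[C@@H](O[C@@H](C)c3ccccc3)[C@H](C1(OC)OC)[C@H](c1ccc(OC)c(OC)c1)[C@H]2C=O
F4 | step 7 | (E)-4-methylbenzenesulfonohydrazone of F3 at the formyl group | C=CC[C@]12CC(=O)[C@@H](O[C@@H](C)c3ccccc3)[C@H](C1(OC)OC)[C@H](c1ccc(OC)c(OC)c1)[C@H]2/C=N/NS(=O)(=O)c1ccc(C)cc1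
F5 | step 6 | 1,1-bis[(R)-1-phenylethoxy]propan-2-one | CC(=O)C(O[C@H](C)c1ccccc1)O[C@H](C)c1ccccc1
F6 | step 6 | 2-(triethylsilyloxy)acrolein bis[(R)-1-phenylethyl] acetal | C=C(O[Si](CC)(CC)CC)C(O[C@H](C)c1ccccc1)O[C@H](C)c1ccccc1
F7 | step 6 | (1S,4R,5S)-5-allyl-8,8-dimethoxy-6-methyl-4-[(R)-1-phenylethoxy]bicyclo[3.2.1]oct-6-en-3-one | C=CC[C@]12[C@@H](O[C@H](C)c3ccccc3)C(=O)C[C@H](C1(OC)OC)C=C2C
F8 | step 6 | (1S,5R)-5-allyl-8,8-dimethoxy-6-methylbicyclo[3.2.1]oct-6-en-3-one | C=CC[C@]12CC(=O)C[C@H](C1(OC)OC)C=C2C
F9 | step 6 | (1S,5R,6R,7R)-5-allyl-7-(3,4-dimethoxyphenyl)-8,8-dimethoxy-6-methylbicyclo[3.2.1]octan-3-one | C=CC[C@]12CC(=O)C[C@H](C1(OC)OC)[C@H](c1ccc(OC)c(OC)c1)[C@H]2C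
F10 | step 6 | (1R,2S,5R,6R,7R)-5-allyl-7-(3,4-dimethoxyphenyl)-2-hydroxy-8,8-dimethoxy-6-methylbicyclo[3.2.1]octan-3-one | C=CC[C@]12CC(=O)[C@@H](O)[C@H](C1(OC)OC)[C@H](c1ccc(OC)c(OC)c1)[C@H]2C
F11 | step 3 | 2-allyl-3-methyl-5-(phenylselanyl)cyclopent-2-en-1-one (racemic) | C=CCC1=C(C)CC([Se]c2ccccc2)C1=O
F12 | step 3 | 1-allyl-5,5-dimethoxy-2-methyl-4-(phenylselanyl)cyclopent-1-ene (racemic) | C=CCC1=C(C)CC([Se]c2ccccc2)C1(OC)OC
F13 | step 3 | 1-allyl-5,5-dimethoxy-2-methyl-4-(phenylseleninyl)cyclopent-1-ene (mixture of stereoisomers) | C=CCC1=C(C)CC([Se](=O)c2ccccc2)C1(OC)OC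
F14 | step 4 | 1-methoxy-1-[(S)-1-phenylethoxy]propan-2-one (both epimers at the acetal carbon) | CC(=O)C(OC)O[C@@H](C)c1ccccc1
F15 | step 4 | triethyl({3-methoxy-3-[(S)-1-phenylethoxy]prop-1-en-2-yl}oxy)silane (both epimers at the acetal carbon) | C=C(O[Si](CC)(CC)CC)C(OC)O[C@@H](C)c1ccccc1
A1 | alternative 1 | methyl 3-(3,4-dimethoxyphenyl)-2-{2-[(4-methoxybenzyloxy)methyl]but-2-enoyl}acrylate (aryl and methyl each trans to the ketone carbon) | COC(=O)/C(=C\c1ccc(OC)c(OC)c1)C(=O)/C(COCc1ccc(OC)cc1)=C/C
A2 | alternative 1 | methyl 3-allyl-5-(3,4-dimethoxyphenyl)-3-[(4-methoxybenzyloxy)methyl]-4-methyl-2-oxocyclopentane-1-carboxylate | C=CC[C@]1(COCc2ccc(OC)cc2)C(=O)[C@@H](C(=O)OC)[C@H](c2ccc(OC)c(OC)c2)[C@H]1C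
A3 | alternative 2 | 3-(1-allyl-2,5-dioxocyclopentyl)-2-methoxyacrylaldehyde (ring carbon and formyl group cis) | C=CCC1(C(=O)CCC1=O)/C=C(OC)\C=O
A4 | alternative 2 | 5-allyl-2-hydroxy-3-methoxybicyclo[3.2.1]oct-3-ene-6,8-dione | C=CC[C@]12C=C(OC)[C@@H](O)[C@H](C1=O)CC2=O
A5 | alternative 3 | trans-3-allyl-5-(3,4-dimethoxyphenyl)-4-methylcyclohepta-2,6-dien-1-one | C=CCC1=CC(=O)C=C[C@H](c2ccc(OC)c(OC)c2)[C@H]1C
A6 | alternative 3 | 5-allyl-7-(3,4-dimethoxyphenyl)-6-methyl-8-nitrobicyclo[3.2.1]octan-3-one | C=CC[C@]12CC(=O)C[C@H]([C@@H]1[N+](=O)[O-])[C@H](c1ccc(OC)c(OC)c1)[C@H]2C
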